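**Retrosynthetic overview**
1. Plastochromenol-8 is traced back to its 6-bromo-3-(p-tolylsulfinyl) derivative. The phenol comes from C6–Br, and C3–H comes from a removable chiral sulfinyl group on C3.
2. The benzene ring is bought. The pyran ring is the only ring formed, and it is cut at C2–C3 and O1–C8a. This gives the C43 methyl ketone (C2=O1 with its methyl group and the all-E chain) and an (E)-2-(2-fluoroaryl)vinyl p-tolyl sulfoxide (C3=C4–C4a=C8a).
3. Enabling feature: O1–C2 of the pyran ring is a ketone C=O in disguise, and C3=C4 is conjugated through C4a with the benzene carbon C8a. One sulfinyl group on C3 therefore acidifies C3–H, activates the ortho C8a–F bond for SNAr, fixes the arene cis to the new bond and carries the chirality.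
4. The ketone comes from solanesol by excision of its two allylic-alcohol carbons. The vinyl sulfoxide comes from 1-bromo-4-fluoro-2,3-dimethylbenzene by ortho-lithiation/formylation and condensation with (S)-methyl p-tolyl sulfoxide.

Key step: step 6

Notation: R8 is the all-E octaprenylmethyl side chain, (3E,7E,11E,15E,19E,23E,27E)-4,8,12,16,20,24,28,32-octamethyltritriaconta-3,7,11,15,19,23,27,31-octaen-1-yl. Chromene numbering (O1, C2, C3, C4, C4a, C5–C8, C8a) is used for the corresponding atoms of all precursors.

Assumption: the sense of induction in the key step follows the non-chelate model given there. Both antipodes of methyl p-tolyl sulfoxide are commercial, so the other antipode would be taken if the sense proved opposite.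

Step 1
Reactants: 1 solanesol
Product: 2 rac-(2S*,3S*)-2,3-epoxysolanesol
Conditions: VO(acac)2 (cat.), t-BuOOH, toluene, 0 °C to rt
Reagents that add atoms: tert-butyl hydroperoxide, CC(C)(C)OO
Why: Hydroxyl-directed vanadium-catalysed epoxidation should touch only the allylic-alcohol alkene among the nine trisubstituted alkenes, and the two stereocentres, formed as a racemate by syn oxygen transfer to the E alkene, are erased in step 2.

Step 2
Reactants: 2 rac-(2S*,3S*)-2,3-epoxysolanesol
Product: 4 all-E octaprenylacetone (R8–CO–CH3), via 1,2,3-triol 3 (not isolated)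
Conditions: H5IO6, THF/H2O, 0 °C
Reagents that add atoms: water, O
Why: Periodic acid should hydrolyse the epoxide to triol 3 and cleave both of its glycol bonds (Malaprade cleavage), which excises the two former allylic-alcohol carbons and leaves the methyl ketone, while isolated trisubstituted alkenes are inert to periodate at 0 °C.

Step 3
Reactants: 5 1-bromo-4-fluoro-2,3-dimethylbenzene
Product: 7 5-bromo-2-fluoro-3,4-dimethylbenzaldehyde, via aryllithium 6 (not isolated)
Conditions: LDA, THF, −78 °C; DMF; aq. HCl
Reagents that add atoms: N,N-dimethylformamide, CN(C)C=O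
Why: Directed ortho-metalation followed by formylation: fluorine is the strongest acidifying substituent, so LDA should lithiate the only C–H next to C–F at a temperature at which neither aryne formation nor bromine migration occurs.

Step 4
Reactants: 8 (S)-methyl p-tolyl sulfoxide; 7 5-bromo-2-fluoro-3,4-dimethylbenzaldehyde
Product: 10 1-(5-bromo-2-fluoro-3,4-dimethylphenyl)-2-[(S)-p-tolylsulfinyl]ethanol (both carbinol epimers), via lithiated sulfoxide 9 (not isolated)
Conditions: LDA, THF, −78 °C; 7; aq. NH4Cl
Reagents that add atoms: none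
Why: Addition of an α-sulfinyl carbanion to an aldehyde, in which the configuration at sulfur is untouched and the new carbinol centre, formed without useful control, is erased in step 5.

Step 5
Reactants: 10 1-(5-bromo-2-fluoro-3,4-dimethylphenyl)-2-[(S)-p-tolylsulfinyl]ethanol
Product: 12 1-bromo-4-fluoro-2,3-dimethyl-5-{(E)-2-[(S)-p-tolylsulfinyl]vinyl}benzene, via mesylate 11 (not isolated)
Conditions: MsCl, Et3N, CH2Cl2, 0 °C; DBU, rt
Reagents that add atoms: none
Why: Mesylation and base-induced E1cB elimination should convert both carbinol epimers into the thermodynamically favoured E vinyl sulfoxide, the geometry that later places the arene cis to the new C2–C3 bond.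

Step 6
Reactants: 12 1-bromo-4-fluoro-2,3-dimethyl-5-{(E)-2-[(S)-p-tolylsulfinyl]vinyl}benzene; 4 all-E octaprenylacetone
Product: 15 (2R)-6-bromo-2,7,8-trimethyl-2-R8-3-[(R)-p-tolylsulfinyl]-2H-chromene, via vinyllithium 13 (not isolated), via lithium alkoxide 14 (not isolated)
Conditions: LDA, THF, −78 °C; 4, −78 to −20 °C; DMPU, 50 °C, dark; chromatography
Reagents that add atoms: none
Why: Proposed new method: LDA removes the C3–H acidified by the sulfinyl group, the geometrically stable vinyllithium 13 adds to the carbonyl carbon of 4 (C2–C3 bond), and the tertiary alkoxide 14, which the E geometry holds cis to the arene, displaces fluoride at C8a by addition–elimination (O1–C8a bond), the Meisenheimer charge being carried through C4a and C4=C3 onto the α-sulfinyl carbon and LiF formation making the sequence irreversible. The closest known reaction types are the carbonyl addition of α-lithiated vinyl sulfoxides and the aldol/SNAr and Michael/SNAr domino annulations of 2-fluoroaryl ketones and acrylates; their union into a formal [4+2] annulation of an unactivated ketone C=O, with only vinylogous activation of the C–F bond, is what is new. The pyran ring, the only ring formed, closes by intramolecular SNAr, a six-membered closure in which O1 attacks the ring carbon C8a. C2 is the only new stereocentre and is controlled by the neighbouring sulfur stereocentre: the carbonyl addition should be reversible at the cyclisation temperature, and in the cyclisation transition state the S–O bond lies syn-periplanar to C3=C4, so that p-tolyl covers one face of C2 and the long chain takes the lone-pair face, which for the (S)-sulfoxide means 2R (the sulfur descriptor becomes R only because C3 now outranks p-tolyl). Because the auxiliary makes the C2 epimers diastereomers, the minor epimer is removed by chromatography at this stage. The step needs addition rather than enolisation of the methyl ketone and attack at C–F rather than C–Br, which the low basicity of the sulfinyl-stabilised anion at −78 °C and the position of fluorine, the only halogen ortho to the activating vinyl sulfoxide and within reach of O1, should secure.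

Step 7
Reactants: 15 (2R)-6-bromo-2,7,8-trimethyl-2-R8-3-[(R)-p-tolylsulfinyl]-2H-chromene
Product: 17 (2R)-6-bromo-2,7,8-trimethyl-2-R8-2H-chromene, via 3-lithiochromene 16 (not isolated)
Conditions: PhLi, THF, −78 °C, 5 min; aq. NH4Cl
Reagents that add atoms: none
Why: Sulfoxide–lithium exchange at sulfur is much faster than bromine–lithium exchange with PhLi at −78 °C, the vinyl ligand leaves as the better carbanion, and 16 is protonated with retention before it can eliminate the aryloxide, so that C2 is untouched.

Step 8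
Reactants: 17 (2R)-6-bromo-2,7,8-trimethyl-2-R8-2H-chromene
Product: 19 plastochromenol-8, via caesium phenolate 18 (not isolated)
Conditions: t-BuBrettPhos Pd G3 (cat.), CsOH·H2O, 1,4-dioxane/H2O (degassed), rt to 40 °C, dark; aq. HCl
Reagents that add atoms: caesium hydroxide, [Cs+].[OH-]
Why: Palladium-catalysed hydroxylation of an aryl bromide (C–O cross-coupling with hydroxide) with a bulky biarylphosphine ligand made for hindered electron-rich bromides, under mild conditions that leave the isolated alkenes, the chromene C3=C4 bond and C2 unchanged.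

**Compound list**
1 | solanesol (all-E nonaprenol) | CC(C)=CCC/C(C)=C/CC/C(C)=C/CC/C(C)=C/CC/C(C)=C/CC/C(C)=C/CC/C(C)=C/CC/C(C)=C/CC/C(C)=C/CO | starting material
2 | rac-(2S*,3S*)-2,3-epoxysolanesol (racemate, one enantiomer drawn) | CC(C)=CCC/C(C)=C/CC/C(C)=C/CC/C(C)=C/CC/C(C)=C/CC/C(C)=C/CC/C(C)=C/CC/C(C)=C/CC[C@]1(C)O[C@H]1CO | intermediate
3 | 2,3-dihydro-2,3-dihydroxysolanesol (1,2,3-triol, stereoisomers irrelevant) | CC(C)=CCC/C(C)=C/CC/C(C)=C/CC/C(C)=C/CC/C(C)=C/CC/C(C)=C/CC/C(C)=C/CC/C(C)=C/CCC(C)(O)C(O)CO | intermediate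
4 | all-E octaprenylacetone, (5E,9E,13E,17E,21E,25E,29E)-6,10,14,18,22,26,30,34-octamethylpentatriaconta-5,9,13,17,21,25,29,33-octaen-2-one | CC(C)=CCC/C(C)=C/CC/C(C)=C/CC/C(C)=C/CC/C(C)=C/CC/C(C)=C/CC/C(C)=C/CC/C(C)=C/CCC(C)=O | intermediate
5 | 1-bromo-4-fluoro-2,3-dimethylbenzene | Cc1c(C)c(Br)ccc1F | starting material
6 | 5-bromo-2-fluoro-3,4-dimethylphenyllithium | Cc1c(C)c(Br)cc([Li])c1F | intermediate
7 | 5-bromo-2-fluoro-3,4-dimethylbenzaldehyde | Cc1c(C)c(Br)cc(C=O)c1F | intermediate
8 | (S)-methyl p-tolyl sulfoxide | C[S@](=O)c1ccc(C)cc1 | starting material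
9 | (S)-(p-tolylsulfinyl)methyllithium | [Li]C[S@](=O)c1ccc(C)cc1 | intermediate
10 | 1-(5-bromo-2-fluoro-3,4-dimethylphenyl)-2-[(S)-p-tolylsulfinyl]ethanol (both carbinol epimers) | Cc1c(C)c(Br)cc(C(O)C[S@](=O)c2ccc(C)cc2)c1F | intermediate
11 | methanesulfonate of 10 | Cc1c(C)c(Br)cc(C(OS(C)(=O)=O)C[S@](=O)c2ccc(C)cc2)c1F | intermediate
12 | 1-bromo-4-fluoro-2,3-dimethyl-5-{(E)-2-[(S)-p-tolylsulfinyl]vinyl}benzene | Cc1c(C)c(Br)cc(/C=C/[S@](=O)c2ccc(C)cc2)c1F | intermediate
13 | α-lithiated 12 (Li on C3, arene cis to Li) | Cc1c(C)c(Br)cc(/C=C(/[S@](=O)c2ccc(C)cc2)[Li])c1F | intermediate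
14 | lithium alkoxide of the (2R) tertiary alcohol adduct (arene cis to C2) | CC(C)=CCC/C(C)=C/CC/C(C)=C/CC/C(C)=C/CC/C(C)=C/CC/C(C)=C/CC/C(C)=C/CC/C(C)=C/CC[C@@](C)(O[Li])/C(=C\c1cc(Br)c(C)c(C)c1F)[S@](=O)c1ccc(C)cc1 | intermediate
15 | (2R)-6-bromo-2,7,8-trimethyl-2-R8-3-[(R)-p-tolylsulfinyl]-2H-chromene | CC(C)=CCC/C(C)=C/CC/C(C)=C/CC/C(C)=C/CC/C(C)=C/CC/C(C)=C/CC/C(C)=C/CC/C(C)=C/CC[C@]1(C)C([S@](=O)c2ccc(C)cc2)=Cc2cc(Br)c(C)c(C)c2O1 | intermediate
16 | (2R)-6-bromo-3-lithio-2,7,8-trimethyl-2-R8-2H-chromene | CC(C)=CCC/C(C)=C/CC/C(C)=C/CC/C(C)=C/CC/C(C)=C/CC/C(C)=C/CC/C(C)=C/CC/C(C)=C/CC[C@]1(C)C([Li])=Cc2cc(Br)c(C)c(C)c2O1 | intermediate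
17 | (2R)-6-bromo-2,7,8-trimethyl-2-R8-2H-chromene | CC(C)=CCC/C(C)=C/CC/C(C)=C/CC/C(C)=C/CC/C(C)=C/CC/C(C)=C/CC/C(C)=C/CC/C(C)=C/CC[C@]1(C)C=Cc2cc(Br)c(C)c(C)c2O1 | intermediate
18 | caesium (2R)-2,7,8-trimethyl-2-R8-2H-chromen-6-olate | CC(C)=CCC/C(C)=C/CC/C(C)=C/CC/C(C)=C/CC/C(C)=C/CC/C(C)=C/CC/C(C)=C/CC/C(C)=C/CC[C@]1(C)C=Cc2cc([O-])c(C)c(C)c2O1.[Cs+] | intermediate
19 | plastochromenol-8, (2R)-2,7,8-trimethyl-2-R8-2H-chromen-6-ol | CC(C)=CCC/C(C)=C/CC/C(C)=C/CC/C(C)=C/CC/C(C)=C/CC/C(C)=C/CC/C(C)=C/CC/C(C)=C/CC[C@]1(C)C=Cc2cc(O)c(C)c(C)c2O1 | target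

**Step count**
- Total step count: 8.
- Longest linear sequence: 6 steps (5 → 7 → 10 → 12 → 15 → 17 → 19).

**The three steps most likely to fail**

**Step 6 (Proposed new method).**
- Facial discrimination between the methyl group and the chain may be poor.
- The ketone may be enolised instead of attacked.
- Fluoride displacement may be sluggish, so that retro-addition and Michael-type consumption of the vinyl sulfoxide by the ketone enolate take over.

The fallback uses known chemistry, sets the stereocentre by catalyst control and makes the two bonds separately. It sets out from 4 and 7 and comes back at 17. A catalytic asymmetric Corey–Chaykovsky epoxidation of 4 would give the terminal (R)-epoxide F1. The conditions are dimethyloxosulfonium methylide, La–Li3–tris(binaphthoxide) of the antipode that gives the R product, a triarylphosphine oxide additive, THF, rt. Excess dimethylsulfonium methylide would open F1 at its CH2 group and eliminate to the (R)-tertiary allylic alcohol F2. The potassium alkoxide of F2 (KH, THF/DMF) would displace the fluoride of 7, which is activated there by the ortho formyl group, to give the aryl ether aldehyde F3. Wittig methylenation would give the styrene F4. Ring-closing metathesis of the two terminal vinyl groups (second-generation NHC-ligated ruthenium benzylidene catalyst, CH2Cl2, 40 °C) would close C3=C4 and deliver 17.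

**Step 7.**
- Bromine–lithium exchange may compete with the sulfoxide exchange.
- The sulfurane may expel p-tolyl instead of the vinyl ligand.
- The vinyllithium may open the pyran ring by β-elimination.

The fallback removes the bromide before any organolithium is used. It sets out from 15 and comes back at 19. The palladium-catalysed hydroxylation of step 8, applied to 15, would give the 6-hydroxy-3-sulfinylchromene F5. Reductive desulfinylation with t-BuLi in the presence of MeOH as an internal proton source (THF, −78 °C) would protonate the vinyl anion as it forms and give 19 directly.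

**Step 8.**
- Oxidative addition at the hindered, electron-rich C–Br bond may be slow.
- Palladium hydrides may isomerise alkenes.
- The phenolate may be oxidised by air.
- If heating becomes necessary, thermal electrocyclic opening of the pyran ring may erode the configuration at C2.

The fallback replaces cross-coupling by a low-temperature main-group sequence. It sets out from 17 and comes back at 19. Bromine–lithium exchange (t-BuLi, THF, −78 °C), trapping with B(OMe)3 and hydrolysis would give the chromen-6-ylboronic acid F6. Oxidation of F6 with NaBO3·4H2O (THF/H2O, rt) would give 19.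

**Further compounds**
F1 | step 6 | (R)-2-methyl-2-R8-oxirane | CC(C)=CCC/C(C)=C/CC/C(C)=C/CC/C(C)=C/CC/C(C)=C/CC/C(C)=C/CC/C(C)=C/CC/C(C)=C/CC[C@]1(C)CO1
F2 | step 6 | (R)-methyl(R8)(vinyl)carbinol (tertiary allylic alcohol) | CC(C)=CCC/C(C)=C/CC/C(C)=C/CC/C(C)=C/CC/C(C)=C/CC/C(C)=C/CC/C(C)=C/CC/C(C)=C/CC[C@@](C)(O)C=C
F3 | step 6 | 5-bromo-3,4-dimethyl-2-{[(R)-methyl(R8)(vinyl)methyl]oxy}benzaldehyde | CC(C)=CCC/C(C)=C/CC/C(C)=C/CC/C(C)=C/CC/C(C)=C/CC/C(C)=C/CC/C(C)=C/CC/C(C)=C/CC[C@](C)(C=C)Oc1c(C)c(C)c(Br)cc1C=O
F4 | step 6 | 1-bromo-2,3-dimethyl-4-{[(R)-methyl(R8)(vinyl)methyl]oxy}-5-vinylbenzene | CC(C)=CCC/C(C)=C/CC/C(C)=C/CC/C(C)=C/CC/C(C)=C/CC/C(C)=C/CC/C(C)=C/CC/C(C)=C/CC[C@](C)(C=C)Oc1c(C)c(C)c(Br)cc1C=C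
F5 | step 7 | (2R)-2,7,8-trimethyl-2-R8-3-[(R)-p-tolylsulfinyl]-2H-chromen-6-ol | CC(C)=CCC/C(C)=C/CC/C(C)=C/CC/C(C)=C/CC/C(C)=C/CC/C(C)=C/CC/C(C)=C/CC/C(C)=C/CC[C@]1(C)C([S@](=O)c2ccc(C)cc2)=Cc2cc(O)c(C)c(C)c2O1
F6 | step 8 | [(2R)-2,7,8-trimethyl-2-R8-2H-chromen-6-yl]boronic acid | CC(C)=CCC/C(C)=C/CC/C(C)=C/CC/C(C)=C/CC/C(C)=C/CC/C(C)=C/CC/C(C)=C/CC/C(C)=C/CC[C@]1(C)C=Cc2cc(B(O)O)c(C)c(C)c2O1
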